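**Retrosynthetic overview**
1. 16 ⇐ 15 ⇐ 14: the naphthazarin is unmasked last from a 1,4,5,8-tetramethoxynaphthalene (oxidative demethylation, then Lewis-acid O-demethylation), with the ester and stereocentre already in place.
2. 14 ⇐ 12 + 13: the cyclobutane, the tertiary C–O bond and the (R) stereocentre come from one catalytic asymmetric cyclopropylcarbinyl-to-cyclobutyl ring expansion in which angelic acid captures the cation.
3. 12 ⇐ 10 ⇐ 7 + 8: the aryl–cyclopropane bond is made by Pd-catalysed coupling of a cyclopropyl Reformatsky reagent, followed by double MeMgBr addition.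
4. 7 ⇐ 6 ⇐ 4 ⇐ 1 + 2: bromination, reductive methylation, and double Friedel–Crafts annulation of hydroquinone with maleic anhydride.
5. Ring order: second six-membered ring of the naphthalene (step 1), cyclopropane (bought in 8), four-membered ring by ring expansion (step 6).

Assumption: the two naphthazarin tautomers (side chain on the quinone ring or on the dihydroxybenzene ring) interconvert rapidly and are one compound; 16 is written in the tautomer of the given SMILES.
Assumption: the sense of induction of the new step 6 cannot be known in advance; the catalyst enantiomer giving the (R)-ester is the one used.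

**Step 1**
Reactants: 1 hydroquinone; 2 maleic anhydride
Product: 4 naphthazarin (5,8-dihydroxy-1,4-naphthoquinone), via aroylacrylic acid 3 (not isolated)
Conditions: AlCl3/NaCl melt (5:1 w/w), 200–220 °C, 5 min; then 2 M HCl, 100 °C
Reagents that add atoms: none
Why: Double Friedel–Crafts acylation (classical naphthazarin synthesis in a melt): the anhydride acylates the ring ortho to one OH to give 3, whose acid closes the second ring on the adjacent position ortho to the other OH with loss of water, and acid hydrolysis frees the chelated product.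

**Step 2**
Reactants: 4 naphthazarin
Product: 6 1,4,5,8-tetramethoxynaphthalene, via leuco-naphthazarin 5 (not isolated)
Conditions: Na2S2O4, NaOH (aq), Bu4NBr (cat.), Me2SO4, THF/H2O, 0 °C → rt, under Ar
Reagents that add atoms: dimethyl sulfate, COS(=O)(=O)OC
Why: Dithionite reduction of the quinone to the tetraphenolate 5 followed by Williamson O-methylation under phase transfer (reductive methylation), which protects all four oxygens as methyl ethers.

**Step 3**
Reactants: 6 1,4,5,8-tetramethoxynaphthalene
Product: 7 2-bromo-1,4,5,8-tetramethoxynaphthalene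
Conditions: N-bromosuccinimide (1.05 equiv), CH2Cl2, 0 °C → rt
Reagents that add atoms: N-bromosuccinimide, O=C1CCC(=O)N1Br
Why: Electrophilic aromatic bromination: the four free positions of the symmetric, electron-rich 6 are equivalent, and the first bromine deactivates the arene enough to stop at the monobromide.

**Step 4**
Reactants: 7 2-bromo-1,4,5,8-tetramethoxynaphthalene; 8 methyl 1-bromocyclopropane-1-carboxylate
Product: 10 methyl 1-(1,4,5,8-tetramethoxynaphthalen-2-yl)cyclopropane-1-carboxylate, via cyclopropylzinc bromide 9 (not isolated)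
Conditions: Zn dust (Me3SiCl-activated), THF, rt; then 7, Pd(P(t-Bu)3)2 (5 mol %), THF, rt → 50 °C
Reagents that add atoms: none
Why: Zinc insertion gives the Reformatsky reagent 9, which undergoes Negishi-type α-arylation with the aryl bromide on the bulky, electron-rich zerovalent palladium catalyst; the zinc enolate avoids the Claisen and ring-opening problems of lithium cyclopropyl ester enolates.

**Step 5**
Reactants: 10 methyl 1-(1,4,5,8-tetramethoxynaphthalen-2-yl)cyclopropane-1-carboxylate
Product: 12 2-[1-(1,4,5,8-tetramethoxynaphthalen-2-yl)cyclopropyl]propan-2-ol, via methyl ketone 11 (not isolated)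
Conditions: MeMgBr (4 equiv), LaCl3·2LiCl (0.3 equiv), THF, 0 °C → rt; aq NH4Cl
Reagents that add atoms: methylmagnesium bromide, C[Mg]Br
Why: Double Grignard addition to an ester: the first equivalent gives ketone 11, which takes the second; the lanthanum salt suppresses enolisation of the hindered ketone, and no stereocentre is formed.

**Step 6**
Reactants: 12 2-[1-(1,4,5,8-tetramethoxynaphthalen-2-yl)cyclopropyl]propan-2-ol; 13 angelic acid ((2Z)-2-methylbut-2-enoic acid)
Product: 14 (1R)-2,2-dimethyl-1-(1,4,5,8-tetramethoxynaphthalen-2-yl)cyclobutyl (2Z)-2-methylbut-2-enoate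
Conditions: 13 (3 equiv), HN[P(=NSO2CF3)(O2C20H10Ar2)]2, Ar = 3,5-(CF3)2C6H3 at the 3,3′-positions of each binaphthalene-2,2′-diolate (IDPi acid, 5 mol %, whichever enantiomer leads to the (R)-ester), 5 Å molecular sieves, CHCl3/cyclohexane 1:1, −40 °C; Et3N quench at −40 °C
Reagents that add atoms: none
Why: Proposed new method: a catalytic asymmetric dehydrative ring-expanding acyloxylation — the confined chiral Brønsted acid ionises the tertiary cyclopropylcarbinol (water is taken up by the sieves) to the cyclopropylcarbinyl cation, a ring C–C bond then shifts to the cationic carbon (cyclopropylcarbinyl-to-cyclobutyl Wagner–Meerwein ring expansion, driven by forming the tertiary benzylic cation stabilised by the electron-rich tetramethoxynaphthyl group), and the planar 1-aryl-2,2-dimethylcyclobutyl cation stays ion-paired in the chiral pocket of the imidodiphosphorimidate anion, which hydrogen-bonds angelic acid and delivers it to one enantiotopic face (told apart by the CMe2 and CH2 flanks and the ortho-methoxy group), so the (R) C–O stereocentre is set under catalyst control at a temperature where the hindered ester should not re-ionise; the closest known reaction types are the racemic acid-mediated cyclopropylcarbinyl–cyclobutyl rearrangement of 1-arylcyclopropyl carbinols and chiral-anion-controlled Wagner–Meerwein shifts and nucleophile captures of tertiary carbocations, none of which has been shown with carboxylic acid capture to give a tertiary cyclobutyl ester.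

**Step 7**
Reactants: 14 (1R)-2,2-dimethyl-1-(1,4,5,8-tetramethoxynaphthalen-2-yl)cyclobutyl (2Z)-2-methylbut-2-enoate
Product: 15 (1R)-1-(5,8-dimethoxy-1,4-dioxo-1,4-dihydronaphthalen-2-yl)-2,2-dimethylcyclobutyl (2Z)-2-methylbut-2-enoate
Conditions: (NH4)2Ce(NO3)6 (2.5 equiv), MeCN/H2O 3:1, 0 °C, 10 min (14 added to the oxidant)
Reagents that add atoms: water, O
Why: Oxidative demethylation of a para-dimethoxyarene by tetravalent cerium (water attacks the arene radical cation and methanol leaves), expected on the ring carrying the acyloxyalkyl group as with 2-(1-acyloxyalkyl) substrates (oxidation of the other ring would lead to the same naphthazarin after step 8), and the fast oxidation turns the ionisable benzylic ester into a non-ionisable quinonyl ester, so the quaternary stereocentre and the angelate are untouched.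

**Step 8**
Reactants: 15 (1R)-1-(5,8-dimethoxy-1,4-dioxo-1,4-dihydronaphthalen-2-yl)-2,2-dimethylcyclobutyl (2Z)-2-methylbut-2-enoate
Product: 16 (1R)-1-(5,8-dihydroxy-1,4-dioxo-1,4-dihydronaphthalen-2-yl)-2,2-dimethylcyclobutyl (2Z)-2-methylbut-2-enoate
Conditions: BCl3 (4 equiv), CH2Cl2, −78 → −20 °C; then H2O/MeOH, 0 °C
Reagents that add atoms: none
Why: Chelation-assisted Lewis-acid cleavage of aryl methyl ethers: both methoxy groups sit peri to a quinone carbonyl and are cleaved selectively by BCl3 at low temperature, while a cation next to the quinone ring is too destabilised for the tertiary ester to ionise.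

**Compound list**
1 | hydroquinone | Oc1ccc(O)cc1 | starting material
2 | maleic anhydride | O=C1OC(=O)C=C1 | starting material
3 | (2Z)-4-(2,5-dihydroxyphenyl)-4-oxobut-2-enoic acid | OC(=O)/C=C\C(=O)c1cc(O)ccc1O | intermediate
4 | naphthazarin (5,8-dihydroxy-1,4-naphthoquinone) | O=C1C=CC(=O)c2c(O)ccc(O)c12 | intermediate
5 | leuco-naphthazarin (naphthalene-1,4,5,8-tetrol, present as its sodium salt) | Oc1ccc(O)c2c(O)ccc(O)c12 | intermediate
6 | 1,4,5,8-tetramethoxynaphthalene | COc1ccc(OC)c2c(OC)ccc(OC)c12 | intermediate
7 | 2-bromo-1,4,5,8-tetramethoxynaphthalene | COc1c(Br)cc(OC)c2c(OC)ccc(OC)c12 | intermediate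
8 | methyl 1-bromocyclopropane-1-carboxylate | COC(=O)C1(Br)CC1 | starting material
9 | bromo[1-(methoxycarbonyl)cyclopropyl]zinc | COC(=O)C1([Zn]Br)CC1 | intermediate
10 | methyl 1-(1,4,5,8-tetramethoxynaphthalen-2-yl)cyclopropane-1-carboxylate | COC(=O)C1(CC1)c1cc(OC)c2c(OC)ccc(OC)c2c1OC | intermediate
11 | 1-[1-(1,4,5,8-tetramethoxynaphthalen-2-yl)cyclopropyl]ethan-1-one | CC(=O)C1(CC1)c1cc(OC)c2c(OC)ccc(OC)c2c1OC | intermediate
12 | 2-[1-(1,4,5,8-tetramethoxynaphthalen-2-yl)cyclopropyl]propan-2-ol | CC(C)(O)C1(CC1)c1cc(OC)c2c(OC)ccc(OC)c2c1OC | intermediate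
13 | angelic acid ((2Z)-2-methylbut-2-enoic acid) | C/C=C(/C)C(=O)O | starting material
14 | (1R)-2,2-dimethyl-1-(1,4,5,8-tetramethoxynaphthalen-2-yl)cyclobutyl (2Z)-2-methylbut-2-enoate | C/C=C(/C)C(=O)O[C@]1(c2cc(OC)c3c(OC)ccc(OC)c3c2OC)CCC1(C)C | intermediate
15 | (1R)-1-(5,8-dimethoxy-1,4-dioxo-1,4-dihydronaphthalen-2-yl)-2,2-dimethylcyclobutyl (2Z)-2-methylbut-2-enoate | C/C=C(/C)C(=O)O[C@]1(C2=CC(=O)c3c(OC)ccc(OC)c3C2=O)CCC1(C)C | intermediate
16 | (1R)-1-(5,8-dihydroxy-1,4-dioxo-1,4-dihydronaphthalen-2-yl)-2,2-dimethylcyclobutyl (2Z)-2-methylbut-2-enoate | C/C=C(/C)C(=O)O[C@]1(C2=CC(=O)c3c(O)ccc(O)c3C2=O)CCC1(C)C | target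

**Total step count:** 8. **Longest linear sequence:** 8 steps (1 and 2 to 16).

**Steps most likely to fail**

Step 6 (the proposed new step). The ester may form with low enantiomeric excess or racemise by re-ionisation. The cation may also lose a proton to the arylcyclobutene, or be captured at a cyclopropane CH2 to give a homoallylic ester. The fallback uses known chemistry and sets out from 12. Stirring 12 with TsOH·H2O (10 mol %) in THF/H2O 4:1 at 40 °C brings about the same cyclopropylcarbinyl-to-cyclobutyl shift with water capture and gives racemic 2,2-dimethyl-1-(1,4,5,8-tetramethoxynaphthalen-2-yl)cyclobutan-1-ol F1. The enantiomers are separated by preparative supercritical-fluid chromatography on an amylose tris(3,5-dimethylphenylcarbamate) phase to give (1R)-2,2-dimethyl-1-(1,4,5,8-tetramethoxynaphthalen-2-yl)cyclobutan-1-ol F2. Deprotonation with KN(SiMe3)2 in THF at −78 °C and acylation with (2Z)-2-methylbut-2-enoic 2,4,6-trichlorobenzoic anhydride F3 (made from 13, 2,4,6-trichlorobenzoyl chloride and Et3N) comes back to the route at 14.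

Step 4. Coupling a tertiary cyclopropyl zinc enolate with an ortho-methoxy, electron-rich aryl bromide builds a very crowded quaternary carbon and may stall. The fallback sets out from 7 and forms the quaternary carbon after the coupling. Compound 7 is coupled under the same palladium catalysis with the unhindered Reformatsky reagent bromo(2-methoxy-2-oxoethyl)zinc F4 (from methyl bromoacetate and Zn) to give methyl 2-(1,4,5,8-tetramethoxynaphthalen-2-yl)acetate F5. Double alkylation of F5 with BrCH2CH2Br (NaH, DMF, 0 °C → rt) closes the cyclopropane and comes back to the route at 10.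

Step 8. BCl3 may ionise or cleave the tertiary ester or isomerise the angelate to the tiglate. The fallback sets out from 15 and replaces Lewis-acid cleavage by a second oxidation and a reduction. Compound 15 is oxidised with AgO and 6 M HNO3 in dioxane at rt, which turns the remaining dimethoxybenzene ring into a quinone and gives (1R)-2,2-dimethyl-1-(1,4,5,8-tetraoxo-1,4,5,8-tetrahydronaphthalen-2-yl)cyclobutyl (2Z)-2-methylbut-2-enoate F6. Reduction of this diquinone by two electrons with aqueous Na2S2O4 in the work-up comes back to the route at 16.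

**Further compounds**
F1 | step 6 | racemic 2,2-dimethyl-1-(1,4,5,8-tetramethoxynaphthalen-2-yl)cyclobutan-1-ol | OC1(c2cc(OC)c3c(OC)ccc(OC)c3c2OC)CCC1(C)C
F2 | step 6 | (1R)-2,2-dimethyl-1-(1,4,5,8-tetramethoxynaphthalen-2-yl)cyclobutan-1-ol | O[C@]1(c2cc(OC)c3c(OC)ccc(OC)c3c2OC)CCC1(C)C
F3 | step 6 | (2Z)-2-methylbut-2-enoic 2,4,6-trichlorobenzoic anhydride | C/C=C(/C)C(=O)OC(=O)c1c(Cl)cc(Cl)cc1Cl
F4 | step 4 | bromo(2-methoxy-2-oxoethyl)zinc | COC(=O)C[Zn]Br
F5 | step 4 | methyl 2-(1,4,5,8-tetramethoxynaphthalen-2-yl)acetate | COC(=O)Cc1cc(OC)c2c(OC)ccc(OC)c2c1OC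
F6 | step 8 | (1R)-2,2-dimethyl-1-(1,4,5,8-tetraoxo-1,4,5,8-tetrahydronaphthalen-2-yl)cyclobutyl (2Z)-2-methylbut-2-enoate | C/C=C(/C)C(=O)O[C@]1(C2=CC(=O)C3=C(C2=O)C(=O)C=CC3=O)CCC1(C)C
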